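**Retrosynthetic overview**
- The lower C4–OH comes last, by hydride reduction of a C4 ketone; before that, the C4(upper)–C6(lower) bond is made by a boron-tethered syn arylation.
- Both flavan halves are the two antipodes of one 2,3-trans-flavan-3-ol. They come from a single achiral 2-aryl-4H-chromene by hydroboration with the two antipodes of IpcBH2, and C4 of each is then oxidised with DDQ.
- The 4H-chromene (ring C with O1) is made by a peroxide-driven ring expansion of a 3-aryl-1H-indene, an aryl shift from carbon to oxygen.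
- The indene is assembled from catechol (as its diphenylmethylene ketal, by ortho-lithiation), N-methoxy-N-methylacrylamide (the C3 unit) and 4-iodophenol (ring B).
- Ring order: five-membered carbocycle, then ring C by expansion (once, shared by both halves), then the interflavan bond, then the last stereocentre.

Assumption: the facial sense of IpcBH2 is taken from 1-arylcycloalkenes (reagent from (+)-α-pinene gives the (2R,3S) alcohol); if it is the reverse, the two reagents simply change places between steps 6 and 7.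

**Step 1**
Reactants: 1 catechol
Product: 2 2,2-diphenyl-1,3-benzodioxole
Conditions: Ph2CCl2, neat, 170 °C
Reagents that add atoms: dichlorodiphenylmethane ClC(Cl)(c1ccccc1)c1ccccc1
Why: Double substitution of the gem-dichloride by the catechol (ketalisation) gives the hydrogenolysable diphenylmethylene ketal, which also directs the next lithiation.

**Step 2**
Reactants: 2 2,2-diphenyl-1,3-benzodioxole; 3 N-methoxy-N-methylacrylamide
Product: 5 1-(2,2-diphenyl-1,3-benzodioxol-4-yl)prop-2-en-1-one, via aryllithium 4 (not isolated)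
Conditions: n-BuLi, TMEDA, THF, 0 °C; then 3, −78 °C; cold 1 M HCl
Reagents that add atoms: none
Why: Directed ortho-metalation beside the ketal oxygen gives 4, which acylates the Weinreb amide once (stable chelated adduct, Weinreb ketone synthesis) to the aryl vinyl ketone; no stereocentre.

**Step 3**
Reactants: 6 4-iodophenol
Product: 7 4-iodophenyl pivalate
Conditions: PivCl, Et3N, DMAP (cat.), CH2Cl2, 0 → 25 °C
Reagents that add atoms: pivaloyl chloride CC(C)(C)C(Cl)=O
Why: Plain O-acylation; the hindered ester survives the Grignard step and later makes ring B a poor migrating group and a poor site for DDQ.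

**Step 4**
Reactants: 7 4-iodophenyl pivalate; 5 1-(2,2-diphenyl-1,3-benzodioxol-4-yl)prop-2-en-1-one
Product: 10 4-[4,5-(diphenylmethylenedioxy)-1H-inden-3-yl]phenyl pivalate, via aryl Grignard reagent 8 (not isolated), via tertiary allylic alcohol 9 (not isolated)
Conditions: iPrMgCl·LiCl, THF, −30 °C; then 5, LaCl3·2LiCl (30 mol%), −40 → 0 °C; aq. NH4Cl; then p-TsOH (cat.), CH2Cl2, 25 °C
Reagents that add atoms: none
Why: Iodine–magnesium exchange tolerates the hindered ester at low temperature, LaCl3-assisted 1,2-addition gives carbinol 9, and acid ionises it to a 1,1-diarylallyl cation whose CH2 terminus closes on the ring A carbon para to a ketal oxygen (intramolecular Friedel–Crafts-type cationic cyclisation; ring B is deactivated), so only the achiral 3-arylindene forms.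

**Step 5**
Reactants: 10 4-[4,5-(diphenylmethylenedioxy)-1H-inden-3-yl]phenyl pivalate
Product: 12 4-[7,8-(diphenylmethylenedioxy)-4H-chromen-2-yl]phenyl pivalate, via silyl peroxide 11 (not isolated)
Conditions: Me3SiOOSiMe3 (1.1 equiv), TfOH (5 mol%), CH2Cl2/HFIP 4:1, −40 → 0 °C; then Et3N
Reagents that add atoms: bis(trimethylsilyl) peroxide C[Si](C)(C)OO[Si](C)(C)C
Why: Proposed new method: Markovnikov protonation of the indene gives the tertiary diarylmethyl cation, which Me3SiOOSiMe3 traps as silyl peroxide 11; acid activation of the O–O bond then triggers a Criegee/Hock-type 1,2-shift of the ring-fused, ortho-oxygenated aryl carbon from carbon to oxygen (ring B is made a poor migrator by its acyloxy group and stays to stabilise the charge), which expands the five-membered carbocycle to the 2-arylchroman-2-ylium ion and installs O1, and loss of H-3 on Et3N quench gives the enol ether under water-free conditions; the closest known reactions are the acid-catalysed Hock rearrangement of cumene and tetralin hydroperoxides and Baeyer–Villiger oxidation with Me3SiOOSiMe3; no stereocentre is formed.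

**Step 6**
Reactants: 12 4-[7,8-(diphenylmethylenedioxy)-4H-chromen-2-yl]phenyl pivalate
Product: 14 4-[(2R,3S)-3-hydroxy-7,8-(diphenylmethylenedioxy)chroman-2-yl]phenyl pivalate, via alkylborane 13 (not isolated)
Conditions: IpcBH2 (from (+)-α-pinene), THF, −25 °C; then Me3NO·2H2O, 45 °C
Reagents that add atoms: trimethylamine N-oxide C[N+](C)(C)[O-]
Why: Asymmetric hydroboration–oxidation (Brown) puts boron on C3 (β to O1, remote from the aryl group) and H on C2 of the same face, so oxidation with retention gives only the 2,3-trans alcohol, and the reagent antipode selects the (2R,3S) face (ee raised by crystallisation if needed).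

**Step 7**
Reactants: 12 4-[7,8-(diphenylmethylenedioxy)-4H-chromen-2-yl]phenyl pivalate
Product: 16 4-[(2S,3R)-3-hydroxy-7,8-(diphenylmethylenedioxy)chroman-2-yl]phenyl pivalate, via alkylborane 15 (not isolated)
Conditions: IpcBH2 (from (−)-α-pinene), THF, −25 °C; then Me3NO·2H2O, 45 °C
Reagents that add atoms: trimethylamine N-oxide C[N+](C)(C)[O-]
Why: The same syn hydroboration–oxidation with the antipodal reagent gives the mirror-image 2,3-trans alcohol (2S,3R) needed for the upper unit.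

**Step 8**
Reactants: 14 4-[(2R,3S)-3-hydroxy-7,8-(diphenylmethylenedioxy)chroman-2-yl]phenyl pivalate
Product: 18 4-[(2R,3R)-3-hydroxy-7,8-(diphenylmethylenedioxy)-4-oxochroman-2-yl]phenyl pivalate, via cis-3,4-diol 17 (not isolated)
Conditions: DDQ (3 equiv), 1,4-dioxane/H2O 9:1, 25 → 40 °C
Reagents that add atoms: water O
Why: DDQ abstracts hydride from C4 (cation stabilised by O1 and the para ketal oxygen), water adds, and the p-alkoxybenzylic alcohol is oxidised again to the aryl ketone (benzylic oxidation); C2 is shielded by its electron-poor aryl group and C2/C3 keep their configuration.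

**Step 9**
Reactants: 18 4-[(2R,3R)-3-hydroxy-7,8-(diphenylmethylenedioxy)-4-oxochroman-2-yl]phenyl pivalate
Product: 19 4-[(2R,3R)-3,7,8-trihydroxy-4-oxochroman-2-yl]phenyl pivalate
Conditions: H2 (1 atm), Pd(OH)2/C, THF/MeOH, 25 °C
Reagents that add atoms: none
Why: Hydrogenolysis of the two benzhydrylic C–O bonds frees the catechol; the conjugated ketone and the ester are inert under these conditions.

**Step 10**
Reactants: 16 4-[(2S,3R)-3-hydroxy-7,8-(diphenylmethylenedioxy)chroman-2-yl]phenyl pivalate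
Product: 20 4-[(2S,3R,4R)-3-hydroxy-4-methoxy-7,8-(diphenylmethylenedioxy)chroman-2-yl]phenyl pivalate
Conditions: DDQ (1.3 equiv), CH2Cl2/MeOH 4:1, 0 → 25 °C
Reagents that add atoms: methanol CO
Why: DDQ oxidative etherification at C4 (benzylic hydride abstraction, then methanol capture, expected mainly cis to the 3-OH); this C4 centre only carries a leaving group and is reset in step 11, so its epimer ratio does not matter.

**Step 11**
Reactants: 19 4-[(2R,3R)-3,7,8-trihydroxy-4-oxochroman-2-yl]phenyl pivalate; 20 4-[(2S,3R,4R)-3-hydroxy-4-methoxy-7,8-(diphenylmethylenedioxy)chroman-2-yl]phenyl pivalate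
Product: 22 4-[(2R,3R)-3,7,8-trihydroxy-6-{(2S,3R,4R)-3-hydroxy-7,8-(diphenylmethylenedioxy)-2-[4-(pivaloyloxy)phenyl]chroman-4-yl}-4-oxochroman-2-yl]phenyl pivalate, via mixed borate ester 21 (not isolated)
Conditions: B(OMe)3 (1.05 equiv), 4 Å MS, THF/PhMe, 50 °C (−MeOH); then CH2Cl2/HFIP 3:1, 0 → 25 °C; MeOH co-evaporation
Reagents that add atoms: none
Why: Proposed new method: B(OMe)3 joins the catechol of 19 and the 3-OH of 20 in one borate ester 21, the Lewis-acidic boron chelates the cis 4-OMe and ionises it in HFIP to the O1/O7-stabilised C4 cation while itself becoming a tetracoordinate borate, which makes the tethered catecholate ring electron-rich and holds its C6 (ortho to O7, the only ring carbon the seven-membered transition state can reach) on the face of O3, so the new C–C bond forms syn to the 3-OH (4R, 3,4-cis) and only at C6; the closest known reactions are boron-mediated aglycon delivery (syn opening of 1,2-anhydro sugars by boronic esters) and boronate-templated ortho-hydroxyalkylation of phenols, whereas the ordinary untethered Friedel–Crafts coupling is mainly 3,4-trans.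

**Step 12**
Reactants: 22 4-[(2R,3R)-3,7,8-trihydroxy-6-{(2S,3R,4R)-3-hydroxy-7,8-(diphenylmethylenedioxy)-2-[4-(pivaloyloxy)phenyl]chroman-4-yl}-4-oxochroman-2-yl]phenyl pivalate
Product: 23 4-[(2R,3R)-3,7,8-trihydroxy-6-{(2S,3R,4R)-3,7,8-trihydroxy-2-[4-(pivaloyloxy)phenyl]chroman-4-yl}-4-oxochroman-2-yl]phenyl pivalate
Conditions: H2 (1 atm), Pd(OH)2/C, THF/MeOH, 25 °C
Reagents that add atoms: none
Why: Hydrogenolysis removes the remaining diphenylmethylene ketal while the molecule still has no benzylic hydroxyl group that could be lost (the lower C4 is a ketone).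

**Step 13**
Reactants: 23 4-[(2R,3R)-3,7,8-trihydroxy-6-{(2S,3R,4R)-3,7,8-trihydroxy-2-[4-(pivaloyloxy)phenyl]chroman-4-yl}-4-oxochroman-2-yl]phenyl pivalate
Product: 25 (2R,3S,4R)-2-(4-hydroxyphenyl)-6-[(2S,3R,4R)-3,7,8-trihydroxy-2-(4-hydroxyphenyl)chroman-4-yl]chroman-3,4,7,8-tetrol, via diol bis-pivalate 24 (not isolated)
Conditions: LiBH4 (excess), THF/MeOH, −20 → 25 °C, Ar; AcOH to pH 6
Reagents that add atoms: none
Why: Borohydride reduction of the 3-hydroxychroman-4-one gives the 3,4-trans alcohol (hydride delivered from the 3-alkoxyborohydride puts H-4 cis to O-3, as in NaBH4 reductions of 2,3-trans-dihydroflavonols), and LiBH4 then reductively cleaves both aryl pivalates; no other centre is touched.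

**Compound list**
1 | catechol (benzene-1,2-diol) | Oc1ccccc1O | starting material
2 | 2,2-diphenyl-1,3-benzodioxole | c1ccc(cc1)C1(Oc2ccccc2O1)c1ccccc1 | intermediate
3 | N-methoxy-N-methylacrylamide | C=CC(=O)N(C)OC | starting material
4 | (2,2-diphenyl-1,3-benzodioxol-4-yl)lithium | [Li]c1cccc2OC(c3ccccc3)(c3ccccc3)Oc12 | intermediate
5 | 1-(2,2-diphenyl-1,3-benzodioxol-4-yl)prop-2-en-1-one | C=CC(=O)c1cccc2OC(c3ccccc3)(c3ccccc3)Oc12 | intermediate
6 | 4-iodophenol | Oc1ccc(I)cc1 | starting material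
7 | 4-iodophenyl pivalate | CC(C)(C)C(=O)Oc1ccc(I)cc1 | intermediate
8 | [4-(pivaloyloxy)phenyl]magnesium chloride | CC(C)(C)C(=O)Oc1ccc([Mg]Cl)cc1 | intermediate
9 | 4-[1-(2,2-diphenyl-1,3-benzodioxol-4-yl)-1-hydroxyprop-2-en-1-yl]phenyl pivalate (racemic) | CC(C)(C)C(=O)Oc1ccc(cc1)C(O)(C=C)c1cccc2OC(c3ccccc3)(c3ccccc3)Oc12 | intermediate
10 | 4-[4,5-(diphenylmethylenedioxy)-1H-inden-3-yl]phenyl pivalate (aryl on C3; C4 and C5 oxygens bridged by CPh2; C3a lies between C3 and C4) | CC(C)(C)C(=O)Oc1ccc(cc1)C1=CCc2ccc3OC(c4ccccc4)(c4ccccc4)Oc3c12 | intermediate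
11 | 4-[6,7-(diphenylmethylenedioxy)-1-(trimethylsilylperoxy)indan-1-yl]phenyl pivalate (racemic) | CC(C)(C)C(=O)Oc1ccc(cc1)C1(OO[Si](C)(C)C)CCc2ccc3OC(c4ccccc4)(c4ccccc4)Oc3c12 | intermediate
12 | 4-[7,8-(diphenylmethylenedioxy)-4H-chromen-2-yl]phenyl pivalate (flav-2-ene) | CC(C)(C)C(=O)Oc1ccc(cc1)C1=CCc2ccc3OC(c4ccccc4)(c4ccccc4)Oc3c2O1 | intermediate
13 | 2,3-trans 3-(isopinocampheylboranyl)flavan, same ring configuration as 14, Ipc from (+)-α-pinene | CC(C)(C)C(=O)Oc1ccc([C@H]2Oc3c(ccc4OC(c5ccccc5)(c5ccccc5)Oc43)C[C@@H]2B[C@H]6[C@H](C)[C@H]7C[C@@H](C6)C7(C)C)cc1 | intermediate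
14 | 4-[(2R,3S)-3-hydroxy-7,8-(diphenylmethylenedioxy)chroman-2-yl]phenyl pivalate | CC(C)(C)C(=O)Oc1ccc([C@H]2Oc3c(ccc4OC(c5ccccc5)(c5ccccc5)Oc43)C[C@@H]2O)cc1 | intermediate
15 | 2,3-trans 3-(isopinocampheylboranyl)flavan, same ring configuration as 16, Ipc from (−)-α-pinene | CC(C)(C)C(=O)Oc1ccc([C@@H]2Oc3c(ccc4OC(c5ccccc5)(c5ccccc5)Oc43)C[C@H]2B[C@@H]6[C@@H](C)[C@@H]7C[C@H](C6)C7(C)C)cc1 | intermediate
16 | 4-[(2S,3R)-3-hydroxy-7,8-(diphenylmethylenedioxy)chroman-2-yl]phenyl pivalate | CC(C)(C)C(=O)Oc1ccc([C@@H]2Oc3c(ccc4OC(c5ccccc5)(c5ccccc5)Oc43)C[C@H]2O)cc1 | intermediate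
17 | 4-[(2R,3S,4S)-3,4-dihydroxy-7,8-(diphenylmethylenedioxy)chroman-2-yl]phenyl pivalate (3,4-cis) | CC(C)(C)C(=O)Oc1ccc([C@H]2Oc3c(ccc4OC(c5ccccc5)(c5ccccc5)Oc43)[C@H](O)[C@@H]2O)cc1 | intermediate
18 | 4-[(2R,3R)-3-hydroxy-7,8-(diphenylmethylenedioxy)-4-oxochroman-2-yl]phenyl pivalate | CC(C)(C)C(=O)Oc1ccc([C@H]2Oc3c(ccc4OC(c5ccccc5)(c5ccccc5)Oc43)C(=O)[C@@H]2O)cc1 | intermediate
19 | 4-[(2R,3R)-3,7,8-trihydroxy-4-oxochroman-2-yl]phenyl pivalate | CC(C)(C)C(=O)Oc1ccc([C@H]2Oc3c(ccc(O)c3O)C(=O)[C@@H]2O)cc1 | intermediate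
20 | 4-[(2S,3R,4R)-3-hydroxy-4-methoxy-7,8-(diphenylmethylenedioxy)chroman-2-yl]phenyl pivalate (3,4-cis) | CC(C)(C)C(=O)Oc1ccc([C@@H]2Oc3c(ccc4OC(c5ccccc5)(c5ccccc5)Oc43)[C@@H](OC)[C@H]2O)cc1 | intermediate
21 | cyclic 7,8-O-borate of 19 carrying the 3-O of 20 as third ligand on boron | CC(C)(C)C(=O)Oc1ccc([C@H]2Oc3c(ccc4OB(O[C@@H]5[C@H](OC)c6ccc7OC(c8ccccc8)(c8ccccc8)Oc7c6O[C@H]5c9ccc(OC(=O)C(C)(C)C)cc9)Oc43)C(=O)[C@@H]2O)cc1 | intermediate
22 | 4-[(2R,3R)-3,7,8-trihydroxy-6-{(2S,3R,4R)-3-hydroxy-7,8-(diphenylmethylenedioxy)-2-[4-(pivaloyloxy)phenyl]chroman-4-yl}-4-oxochroman-2-yl]phenyl pivalate | CC(C)(C)C(=O)Oc1ccc([C@H]2Oc3c(cc([C@@H]4c5ccc6OC(c7ccccc7)(c7ccccc7)Oc6c5O[C@@H](c5ccc(OC(=O)C(C)(C)C)cc5)[C@@H]4O)c(O)c3O)C(=O)[C@@H]2O)cc1 | intermediate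
23 | 4-[(2R,3R)-3,7,8-trihydroxy-6-{(2S,3R,4R)-3,7,8-trihydroxy-2-[4-(pivaloyloxy)phenyl]chroman-4-yl}-4-oxochroman-2-yl]phenyl pivalate | CC(C)(C)C(=O)Oc1ccc([C@H]2Oc3c(cc([C@@H]4c5ccc(O)c(O)c5O[C@@H](c5ccc(OC(=O)C(C)(C)C)cc5)[C@@H]4O)c(O)c3O)C(=O)[C@@H]2O)cc1 | intermediate
24 | 4-[(2R,3S,4R)-3,4,7,8-tetrahydroxy-6-{(2S,3R,4R)-3,7,8-trihydroxy-2-[4-(pivaloyloxy)phenyl]chroman-4-yl}chroman-2-yl]phenyl pivalate | CC(C)(C)C(=O)Oc1ccc([C@H]2Oc3c(cc([C@@H]4c5ccc(O)c(O)c5O[C@@H](c5ccc(OC(=O)C(C)(C)C)cc5)[C@@H]4O)c(O)c3O)[C@@H](O)[C@@H]2O)cc1 | intermediate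
25 | (2R,3S,4R)-2-(4-hydroxyphenyl)-6-[(2S,3R,4R)-3,7,8-trihydroxy-2-(4-hydroxyphenyl)chroman-4-yl]chroman-3,4,7,8-tetrol (CNP0391561.8) | Oc1ccc([C@H]2Oc3c(cc([C@@H]4c5ccc(O)c(O)c5O[C@@H](c5ccc(O)cc5)[C@@H]4O)c(O)c3O)[C@@H](O)[C@@H]2O)cc1 | target

**Step count and risks**
Total steps: 13. Longest linear sequence: 10 steps (1 → 2 → 5 → 10 → 12 → 14 → 18 → 19 → 22 → 23 → 25, i.e. steps 1, 2, 4, 5, 6, 8, 9, 11, 12, 13).

Steps most likely to fail:

1. Step 5 (proposed new ring expansion). Risks are migration of ring B instead of ring A, cationic oligomerisation of the indene, and over-oxidation of the enol ether. The fallback uses known chemistry and keeps a ring expansion, but moves it to a ketone where only one aryl group can migrate. It sets out from 5 and returns at 12. Vinyl ketone 5 is closed by a Nazarov cyclisation (TfOH, CH2Cl2, 0 °C, brief) to 6,7-(diphenylmethylenedioxy)indan-1-one F1. Baeyer–Villiger oxidation (mCPBA, NaHCO3, CH2Cl2) with aryl migration expands it to the lactone 7,8-(diphenylmethylenedioxy)chroman-2-one F2. Single addition of Grignard reagent 8 (made from 7 as in step 4) at −78 °C gives 4-[3-(4-hydroxy-2,2-diphenyl-1,3-benzodioxol-5-yl)propanoyl]phenyl pivalate F3. Cyclodehydration of its lactol form (p-TsOH cat., PhMe, water removal) gives 12.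

2. Step 11 (proposed new tethered coupling). Risks are a poorly nucleophilic ring A in 19, borate scrambling, and elimination of 20 to the flavan-3-one. The fallback is the known untethered thioether route; it sets out from 20 (with 19) and returns at 22. Thiolysis of 20 (BnSH, SnCl4, CH2Cl2, −20 °C) gives 4-[(2S,3S,4S)-4-(benzylsulfanyl)-3-hydroxy-7,8-(diphenylmethylenedioxy)chroman-2-yl]phenyl pivalate F4. Thiophilic activation with AgBF4 (THF, 0 °C) in the presence of 19 couples it at C6 through the free C4 cation. This is not stereocontrolled, so 22 is separated by chromatography from its upper-unit C4 epimer 4-[(2R,3R)-3,7,8-trihydroxy-6-{(2S,3R,4S)-3-hydroxy-7,8-(diphenylmethylenedioxy)-2-[4-(pivaloyloxy)phenyl]chroman-4-yl}-4-oxochroman-2-yl]phenyl pivalate F5, and 22 goes on to step 12.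

3. Step 6 (and its mirror, step 7). Risks are modest ee on this aryl enol ether and β-aryloxy elimination of the borane. The fallback replaces reagent control by resolution; it sets out from 12 and returns at 14 and 16. Hydroboration with BH3·SMe2 (THF, 0 °C), then Me3NO, gives the racemic 2,3-trans alcohol (14 + 16). Lipase-catalysed acylation with vinyl acetate (Burkholderia cepacia lipase, MTBE, 30 °C) esterifies one antipode. Written for the case where 16 reacts faster, this gives 4-[(2S,3R)-3-acetoxy-7,8-(diphenylmethylenedioxy)chroman-2-yl]phenyl pivalate F6 and leaves 14. After separation, F6 is de-acetylated by the same lipase in phosphate buffer/MTBE (the pivalate is untouched) to give 16. If the enzyme prefers 14, the roles are exchanged and both antipodes are still obtained.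

**Further compounds**
F1 | step 5 | 6,7-(diphenylmethylenedioxy)indan-1-one | O=C1CCc2ccc3OC(c4ccccc4)(c4ccccc4)Oc3c12
F2 | step 5 | 7,8-(diphenylmethylenedioxy)chroman-2-one | O=C1CCc2ccc3OC(c4ccccc4)(c4ccccc4)Oc3c2O1
F3 | step 5 | 4-[3-(4-hydroxy-2,2-diphenyl-1,3-benzodioxol-5-yl)propanoyl]phenyl pivalate | CC(C)(C)C(=O)Oc1ccc(cc1)C(=O)CCc1ccc2OC(c3ccccc3)(c3ccccc3)Oc2c1O
F4 | step 11 | 4-[(2S,3S,4S)-4-(benzylsulfanyl)-3-hydroxy-7,8-(diphenylmethylenedioxy)chroman-2-yl]phenyl pivalate | CC(C)(C)C(=O)Oc1ccc([C@@H]2Oc3c(ccc4OC(c5ccccc5)(c5ccccc5)Oc43)[C@H](SCc5ccccc5)[C@H]2O)cc1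
F5 | step 11 | 4-[(2R,3R)-3,7,8-trihydroxy-6-{(2S,3R,4S)-3-hydroxy-7,8-(diphenylmethylenedioxy)-2-[4-(pivaloyloxy)phenyl]chroman-4-yl}-4-oxochroman-2-yl]phenyl pivalate | CC(C)(C)C(=O)Oc1ccc([C@H]2Oc3c(cc([C@H]4c5ccc6OC(c7ccccc7)(c7ccccc7)Oc6c5O[C@@H](c5ccc(OC(=O)C(C)(C)C)cc5)[C@@H]4O)c(O)c3O)C(=O)[C@@H]2O)cc1
F6 | step 6 | 4-[(2S,3R)-3-acetoxy-7,8-(diphenylmethylenedioxy)chroman-2-yl]phenyl pivalate | CC(C)(C)C(=O)Oc1ccc([C@@H]2Oc3c(ccc4OC(c5ccccc5)(c5ccccc5)Oc43)C[C@H]2OC(C)=O)cc1
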